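**Retrosynthetic overview** (side chain numbered C1'–C16' from the ring)
- No ring is built: the six-membered ring is bought as an arene and unveiled as the quinone in the last step by oxidative demethylation.
- Key disconnection C5'–C6' (sp3–sp2): nickel-electrocatalytic decarboxylative alkenylation joins a western aryl-hexenoic acid to an eastern (E)-alkenyl iodide that already carries the free (10R,11R)-diol.
- Western acid: aryl Grignard reagent plus lavender lactone, copper-catalysed anti-SN2' opening (sets the 2'E olefin).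
- Eastern iodide: syn-carboalumination/iodination of an alkyne diol (sets the 6'E olefin), which comes from chelation-controlled homoprenyl Grignard addition to an (R)-α-hydroxy methyl ketone (sets C11').
- C10' is bought with methyl (R)-glycidate, the only source of chirality; a propargyl unit is added at C3 of the epoxide.

Assumption: 1-bromo-2,5-dimethoxy-3-methylbenzene, lavender lactone, methyl (R)-glycidate, propargyl bromide and 5-bromo-2-methylpent-2-ene are taken as catalogue compounds.

**Step 1**
Reactants: 1 1-bromo-2,5-dimethoxy-3-methylbenzene; 2 5-methyl-5-vinyldihydrofuran-2(3H)-one (lavender lactone, racemic)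
Product: 4 (E)-6-(2,5-dimethoxy-3-methylphenyl)-4-methylhex-4-enoic acid, via aryl Grignard reagent 3 (not isolated)
Conditions: Mg, THF, 50 °C; then 2, CuBr·SMe2 (10 mol %), THF/Me2S, −30 to 0 °C; 1 M HCl
Reagents that add atoms: none
Why: Copper-catalysed anti-SN2' (allylic) substitution of a γ-vinyl lactone by an aryl Grignard reagent puts the aryl group on the terminal vinyl carbon and expels the carboxylate; the E olefin is favoured because the methyl group, not the ring methylene, eclipses the vinyl unit in the reactive conformer (expected about 9:1 or better, Z acid removed by recrystallising the dicyclohexylammonium salt).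

**Step 2**
Reactants: 5 methyl (2R)-oxirane-2-carboxylate; 6 3-bromoprop-1-yne
Product: 8 methyl (2R)-2-hydroxyhex-5-ynoate, via allenylmagnesium bromide 7 (not isolated)
Conditions: 6, Mg, HgCl2 (1 mol %), Et2O, 0 °C; then 5, CuBr·SMe2 (10 mol %), Et2O/THF, −78 to −40 °C; 1 M HCl
Reagents that add atoms: none
Why: Copper-catalysed Grignard opening of a glycidic ester (SN2 at the unsubstituted C3), with the allenyl reagent reacting through its γ-carbon (SE2') to give the propargyl product; C2 is bought with 5 and is not touched.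

**Step 3**
Reactants: 8 methyl (2R)-2-hydroxyhex-5-ynoate
Product: 10 (3R)-3-hydroxyhept-6-yn-2-one, via Weinreb amide 9 (not isolated)
Conditions: MeNH(OMe)·HCl (1.5 equiv), MeMgCl (7 equiv), THF, −20 °C to rt; 1 M HCl, 0 °C
Reagents that add atoms: methylmagnesium chloride, C[Mg]Cl
Why: One-pot Weinreb ketone synthesis (ester aminolysis by the magnesium amide, then Grignard addition that stops at the chelated tetrahedral adduct); the α-stereocentre sits as its magnesium alkoxide and is not enolised.

**Step 4**
Reactants: 10 (3R)-3-hydroxyhept-6-yn-2-one; 11 5-bromo-2-methylpent-2-ene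
Product: 13 (5R,6R)-6,10-dimethylundec-9-en-1-yne-5,6-diol, via homoprenyl Grignard reagent 12 (not isolated)
Conditions: 11, Mg, THF, rt; then 10 added to 12 (3.5 equiv), THF, −78 to −30 °C; aq. NH4Cl
Reagents that add atoms: none
Why: Cram-chelate (cyclic model) Grignard addition: the first equivalent makes the magnesium alkoxide, which locks C=O and C3–O in a five-membered chelate, and the next adds from the face of the small C3–H, anti to the C4 chain, so the bought (5R) centre sets the tertiary carbinol as (6R) (expected dr at least 10:1).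

**Step 5**
Reactants: 13 (5R,6R)-6,10-dimethylundec-9-en-1-yne-5,6-diol
Product: 15 (1E,5R,6R)-1-iodo-2,6,10-trimethylundeca-1,9-diene-5,6-diol, via alkenylalane 14 (not isolated)
Conditions: AlMe3 (5 equiv), Cp2ZrCl2 (0.3 equiv), H2O (1 equiv), CH2Cl2, −20 °C to rt; then I2 (1.5 equiv), THF, −30 °C; aq. potassium sodium tartrate, Na2S2O3
Reagents that add atoms: trimethylaluminium, C[Al](C)C; iodine, [I][I]
Why: Negishi zirconium-catalysed syn-carboalumination of the terminal alkyne (methyl to the internal carbon, aluminium to the terminus) and iodinolysis with retention give the (E)-2-methylalkenyl iodide; the diol rides through as its aluminium alkoxide and the trisubstituted alkene is inert.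

**Step 6**
Reactants: 4 (E)-6-(2,5-dimethoxy-3-methylphenyl)-4-methylhex-4-enoic acid; 15 (1E,5R,6R)-1-iodo-2,6,10-trimethylundeca-1,9-diene-5,6-diol
Product: 17 (6R,7R,10E,14E)-16-(2,5-dimethoxy-3-methylphenyl)-2,6,10,14-tetramethylhexadeca-2,10,14-triene-6,7-diol, via N-acyloxyphthalimide ester 16 (not isolated)
Conditions: 4 (2 equiv), N-hydroxyphthalimide, DIC, DMF, rt, 2 h; then 15 (1 equiv), NiCl2·6H2O (20 mol %), 2,2'-bipyridine (20 mol %), AgNO3 (0.3 equiv), Mg anode, RVC cathode, undivided cell, constant current (about 2.5 F/mol), rt; 1 M HCl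
Reagents that add atoms: none
Why: Proposed new method: nickel-electrocatalytic decarboxylative alkenylation on a silver-nanoparticle-coated cathode is established for simple terpenoid fragments but not for an alkenyl iodide with a free secondary/tertiary 1,2-diol paired with an ester made in situ from an acid bearing an oxidation-prone hydroquinone diether; it should work because every redox event is cathodic (the magnesium anode is sacrificial, so arene and alkenes never see an oxidising potential), no base is present to deprotonate the diol or drive acyl transfer, low-valent nickel–bipyridine inserts into the C–I bond with retention of the E geometry, one-electron reduction of 16 releases CO2 and a primary homoallylic radical that is captured by the alkenylnickel species faster than reversible 3-exo cyclisation can scramble the 2'E olefin, and reductive elimination from trivalent nickel forms C5'–C6'; closest known reaction type: nickel-catalysed reductive (electrochemical) decarboxylative alkenylation of N-acyloxyphthalimides with alkenyl halides.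

**Step 7**
Reactants: 17 (6R,7R,10E,14E)-16-(2,5-dimethoxy-3-methylphenyl)-2,6,10,14-tetramethylhexadeca-2,10,14-triene-6,7-diol
Product: 18 2-[(2E,6E,10R,11R)-10,11-dihydroxy-3,7,11,15-tetramethylhexadeca-2,6,14-trien-1-yl]-6-methylcyclohexa-2,5-diene-1,4-dione
Conditions: (NH4)2Ce(NO3)6 (2.3 equiv), MeCN/H2O 2:1, 0 °C, 10 min
Reagents that add atoms: water, O
Why: Oxidative demethylation of a hydroquinone dimethyl ether by tetravalent cerium (two one-electron oxidations, water adds to the arene radical cation, methanol leaves) is far faster at 0 °C than cerium-mediated glycol cleavage, so the diol and the three alkenes survive and no stereocentre is touched.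

**Compound list**
1 | 1-bromo-2,5-dimethoxy-3-methylbenzene | COc1cc(C)c(OC)c(Br)c1 | starting material
2 | 5-methyl-5-vinyldihydrofuran-2(3H)-one (lavender lactone, racemic) | CC1(C=C)CCC(=O)O1 | starting material
3 | (2,5-dimethoxy-3-methylphenyl)magnesium bromide | COc1cc(C)c(OC)c([Mg]Br)c1 | intermediate
4 | (E)-6-(2,5-dimethoxy-3-methylphenyl)-4-methylhex-4-enoic acid | COc1cc(C)c(OC)c(C/C=C(\C)CCC(=O)O)c1 | intermediate
5 | methyl (2R)-oxirane-2-carboxylate (methyl (R)-glycidate) | COC(=O)[C@H]1CO1 | starting material
6 | 3-bromoprop-1-yne (propargyl bromide) | BrCC#C | starting material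
7 | propa-1,2-dien-1-ylmagnesium bromide (allenylmagnesium bromide) | C=C=C[Mg]Br | intermediate
8 | methyl (2R)-2-hydroxyhex-5-ynoate | COC(=O)[C@H](O)CCC#C | intermediate
9 | (2R)-2-hydroxy-N-methoxy-N-methylhex-5-ynamide | CON(C)C(=O)[C@H](O)CCC#C | intermediate
10 | (3R)-3-hydroxyhept-6-yn-2-one | CC(=O)[C@H](O)CCC#C | intermediate
11 | 5-bromo-2-methylpent-2-ene | CC(C)=CCCBr | starting material
12 | (4-methylpent-3-en-1-yl)magnesium bromide | CC(C)=CCC[Mg]Br | intermediate
13 | (5R,6R)-6,10-dimethylundec-9-en-1-yne-5,6-diol | CC(C)=CCC[C@@](C)(O)[C@H](O)CCC#C | intermediate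
14 | [(1E,5R,6R)-5,6-dihydroxy-2,6,10-trimethylundeca-1,9-dien-1-yl]dimethylalane (drawn as the free diol; in the flask the hydroxyls are aluminium alkoxides) | CC(C)=CCC[C@@](C)(O)[C@H](O)CC/C(C)=C/[Al](C)C | intermediate
15 | (1E,5R,6R)-1-iodo-2,6,10-trimethylundeca-1,9-diene-5,6-diol | CC(C)=CCC[C@@](C)(O)[C@H](O)CC/C(C)=C/I | intermediate
16 | 1,3-dioxoisoindolin-2-yl (E)-6-(2,5-dimethoxy-3-methylphenyl)-4-methylhex-4-enoate | COc1cc(C)c(OC)c(C/C=C(\C)CCC(=O)ON2C(=O)c3ccccc3C2=O)c1 | intermediate
17 | (6R,7R,10E,14E)-16-(2,5-dimethoxy-3-methylphenyl)-2,6,10,14-tetramethylhexadeca-2,10,14-triene-6,7-diol | CC(C)=CCC[C@@](C)(O)[C@H](O)CC/C(C)=C/CC/C(C)=C/Cc1cc(OC)cc(C)c1OC | intermediate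
18 | 2-[(2E,6E,10R,11R)-10,11-dihydroxy-3,7,11,15-tetramethylhexadeca-2,6,14-trien-1-yl]-6-methylcyclohexa-2,5-diene-1,4-dione | CC(C)=CCC[C@@](C)(O)[C@H](O)CC/C(C)=C/CC/C(C)=C/CC1=CC(=O)C=C(C)C1=O | target

**Step count**
Total: 7 steps. Longest linear sequence: 6 steps (5 → 8 → 10 → 13 → 15 → 17 → 18).

**Steps most likely to fail, with fallbacks**

Step 6 (the proposed new coupling). The free diol could be acylated by the activated ester or bind nickel, and the homoallylic radical could erode the 2'E geometry. The fallback uses known chemistry, sets out from 15 and from 4 (through isolated 16) and comes back at 17. Compound 15 is protected with 2,2-dimethoxypropane/PPTS as (4R,5R)-4-[(3E)-4-iodo-3-methylbut-3-en-1-yl]-2,2,5-trimethyl-5-(4-methylpent-3-en-1-yl)-1,3-dioxolane F7. Iodine–lithium exchange (t-BuLi, −78 °C) and ZnCl2 give the alkenylzinc chloride F8. This is coupled thermally with isolated 16 under Ni(acac)2/2,2'-bipyridine (the published nickel-catalysed decarboxylative alkenylation of redox-active esters with alkenylzinc reagents) to give the coupled acetonide (4R,5R)-4-[(3E,7E)-9-(2,5-dimethoxy-3-methylphenyl)-3,7-dimethylnona-3,7-dien-1-yl]-2,2,5-trimethyl-5-(4-methylpent-3-en-1-yl)-1,3-dioxolane F9. Aqueous acetic acid then frees 17.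

Step 2. The Grignard reagent may attack the ester, or the copper species may deliver allenyl rather than propargyl product. The fallback sets out from 5 (and 7) and comes back at 10. Compound 5 is saponified (LiOH, THF/H2O, 0 °C) to lithium (2R)-oxirane-2-carboxylate F5. With no ester left, uncatalysed opening by 7 at C3 (THF, 0 °C; 1 M HCl) gives (2R)-2-hydroxyhex-5-ynoic acid F6. Excess MeLi (then Me3SiCl and aqueous acid) converts the lithium carboxylate directly into 10, bypassing 8 and 9.

Step 1. The lactone carbonyl may be attacked, or the E/Z ratio of the new trisubstituted olefin may be too low. The fallback sets out from 1 (through 3) and comes back at 4. Grignard reagent 3 is alkylated with 1-bromo-3-methylbut-2-ene (THF, 0 °C) to give 1,4-dimethoxy-2-methyl-6-(3-methylbut-2-en-1-yl)benzene F1. SeO2 (cat.)/t-BuOOH, then NaBH4, oxidises the E-methyl group selectively to (E)-4-(2,5-dimethoxy-3-methylphenyl)-2-methylbut-2-en-1-ol F2. PBr3 gives (E)-1-(4-bromo-3-methylbut-2-en-1-yl)-2,5-dimethoxy-3-methylbenzene F3. Alkylation of the lithium enolate of ethyl acetate gives ethyl (E)-6-(2,5-dimethoxy-3-methylphenyl)-4-methylhex-4-enoate F4, and LiOH saponification gives 4.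

**Further compounds**
F1 | step 1 | 1,4-dimethoxy-2-methyl-6-(3-methylbut-2-en-1-yl)benzene | COc1cc(C)c(OC)c(CC=C(C)C)c1
F2 | step 1 | (E)-4-(2,5-dimethoxy-3-methylphenyl)-2-methylbut-2-en-1-ol | COc1cc(C)c(OC)c(C/C=C(\C)CO)c1
F3 | step 1 | (E)-1-(4-bromo-3-methylbut-2-en-1-yl)-2,5-dimethoxy-3-methylbenzene | COc1cc(C)c(OC)c(C/C=C(\C)CBr)c1
F4 | step 1 | ethyl (E)-6-(2,5-dimethoxy-3-methylphenyl)-4-methylhex-4-enoate | CCOC(=O)CC/C(C)=C/Cc1cc(OC)cc(C)c1OC
F5 | step 2 | lithium (2R)-oxirane-2-carboxylate | [Li+].[O-]C(=O)[C@H]1CO1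
F6 | step 2 | (2R)-2-hydroxyhex-5-ynoic acid | OC(=O)[C@H](O)CCC#C
F7 | step 6 | (4R,5R)-4-[(3E)-4-iodo-3-methylbut-3-en-1-yl]-2,2,5-trimethyl-5-(4-methylpent-3-en-1-yl)-1,3-dioxolane | CC(C)=CCC[C@@]1(C)OC(C)(C)O[C@@H]1CC/C(C)=C/I
F8 | step 6 | [(1E)-2-methyl-4-[(4R,5R)-2,2,5-trimethyl-5-(4-methylpent-3-en-1-yl)-1,3-dioxolan-4-yl]but-1-en-1-yl]zinc chloride | CC(C)=CCC[C@@]1(C)OC(C)(C)O[C@@H]1CC/C(C)=C/[Zn]Cl
F9 | step 6 | (4R,5R)-4-[(3E,7E)-9-(2,5-dimethoxy-3-methylphenyl)-3,7-dimethylnona-3,7-dien-1-yl]-2,2,5-trimethyl-5-(4-methylpent-3-en-1-yl)-1,3-dioxolane | CC(C)=CCC[C@@]1(C)OC(C)(C)O[C@@H]1CC/C(C)=C/CC/C(C)=C/Cc1cc(OC)cc(C)c1OC
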